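## The problem

The target 26 is a trans-2,3-disubstituted 2,3-dihydro-4H-furo[3,2-c]pyran-4-one. A 2-pyranone (ring A: C3a, C4, O5, C6, C7, C7a) is fused through C3a–C7a to a dihydrofuran (ring B: O1, C2, C3, C3a, C7a). C2 carries a 3,4-dihydroxyphenyl group, C3 a 4-hydroxy-2-oxo-2H-pyran-6-yl group (ring C) and C6 an (E)-4-hydroxystyryl group. The only stereocentres are C2 (S) and C3 (S), adjacent and trans; trans is the thermodynamic arrangement, so either centre can correct the other as long as the other one survives. Both are fragile: C2–O1 is the benzylic ether of a vinylogous acid with a para-oxygenated aryl group and ionises under acid, while C3–H lies between two pyranone rings and β to O1, so that a C3 carbanion, or proton loss from a C2 cation, opens ring B and erases both centres together. The free catechol and phenol are oxidisable, both 2-pyranones are lactones that do not tolerate strong nucleophiles, and the styryl double bond excludes hydrogenolysis in the final deprotection. The enabling feature is that O1–C2–C3–C3a–C4(=O) is a γ-aryl-γ-butyrolactone if O1 is bonded to C4 instead of C7a, with C7a–C7–C6 as a 1,3-diketone on the lactone α-carbon: rings A and B together are the dehydrated isomer of an α-(3,5-dioxoacyl) lactone. A trans-β,γ-disubstituted lactone of this kind is the direct product of an auxiliary-controlled succinate aldol reaction, and ring C, itself a triketide lactone, can be grown from a carbonyl group on C3.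

## Retrosynthesis

**26 from 25.** The three aryl O–benzyl bonds are cut last. Benzyl is the one phenol protecting group that should survive every earlier operation (boron aldol, borane, amide bases, hot sulfonic acid, fluoride, periodinane, BF3). The forward step must cleave three aryl ethers without hydrogen, because of the styryl group, and without opening C2–O1.

**25 from 23, and 23 from 19 and 21.** Ring C is opened at O1'–C2' to the acylketene 24, which is the thermolysis product of the keto-dioxinone 23. Then the C5'–C6' bond is cut, through alcohol 22, to the C3 aldehyde 19 and the silyl dienol ether 21, made from 20. The neighbouring cut, C-acylation of a dioxinone dienolate by a C3 acid chloride, is one step shorter but exposes the acidic C3–H with its β-oxygen to a strong base. The Lewis-acid aldol does not. Ring C shrinks to a formyl group; the forward sequence asks for γ-selective addition, an oxidation and a neutral thermolysis.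

**19 from 18 from 17.** These are adjustments of oxidation state and protection at the C3 carbon. That carbon is carried through the key step as a silyl ether. A free hydroxymethyl group would offer a second five-membered closure onto C7a, and a carboxyl derivative would not survive the enolate chemistry before it.

**17 from 15 (key disconnection).** C4–O5 and O1–C7a are cut and O1 is rejoined to C4, giving the α-(3,5-dioxoacyl) lactone 15. The alternative cuts at O1–C2, at C2–C3 with O1–C2, or at C3–C3a all leave C2 or C3 to be created on a finished pyranone. This cut moves both stereocentres into a monocyclic lactone where trans control and absolute control are routine, and it closes rings A and B together with the styryl group already in place. The forward reaction must be an acid-mediated cascade that attaches the two oxygens to the right carbons and leaves C2–O1 and C3 alone.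

**15 from 11 and 14.** The C6–C7 bond is cut: the terminal carbanion of the dianion of acetyl lactone 11 is acylated by the cinnamic N-methoxy-N-methylamide 14, made from acid 12 through acyl imidazole 13. This brings in the whole styryl arm as a commercial cinnamic acid; the forward step asks for terminal C-acylation without conjugate addition.

**11 from 10.** The C3a–C7a bond is cut, a C-acetylation of the lactone enolate. The lactone has a single enolisable position, and the enolate has no β-leaving group.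

**10 from 9 from 8.** Silylation and chemoselective reduction of the paraconic acid 8. The carboxyl of 8 is already at the oxidation level ring C needs. It is reduced nevertheless, because an ester at that position would be deprotonated by the bases of the next two steps and would open the lactone by β-elimination. This costs three redox and protection steps later.

**8 from 6, and 6 from 3 and 4.** The auxiliary is removed (6 to 8 through percarboxylate 7). Then C2–C3 and the lactone C–O bond are cut in an aldol–lactonisation of the succinoyl imide 3 with aldehyde 4 through aldolate 5. One reaction sets both stereocentres, and a syn aldol necessarily gives the trans lactone. Imide 3 comes from auxiliary 1 and acid chloride 2.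

## Roads not taken

**Alternative 1:** Ring B is made by contracting a six-membered ring, forming C3–C3a. The substrate would be (2S)-2-[3,4-bis(benzyloxy)phenyl]-7-methyl-2,3-dihydro-4H,5H-pyrano[4,3-b]pyran-4,5-dione A1. The trivalent iodine reagent PhI(OAc)2, with trimethyl orthoformate and H2SO4, would iodinate the enol ether of the ring ketone at its CH2 carbon. The ring-fusion pyranone carbon then migrates from the ketone carbon to that carbon with loss of iodobenzene, giving the methyl ester A2, methyl (2S,3S)-trans-2-[3,4-bis(benzyloxy)phenyl]-6-methyl-4-oxo-2,3-dihydro-4H-furo[3,2-c]pyran-3-carboxylate.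

- Merits: the reaction type is established for 2-arylchroman-4-ones, trans is set under C2 control, and C3 arrives as a carboxylate. On this last point the road is better than the chosen plan, which spends a reduction, a silylation, a desilylation and two oxidations on the same carbon.
- Weak points: the single stereocentre of A1 is a β-oxygenated benzylic ketone position that racemises by retro-oxa-Michael opening in strong acid. The electron-rich aryl group on C2 competes as the migrating group and is itself oxidisable by the iodane. A2 carries only a methyl group at C6, so the styryl arm must be added by a base-mediated condensation while the C3 ester makes C3–H acidic and ring B easy to open.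
- Comparison: the chosen plan sets against the better redox economy a secure source of both configurations and a styryl group that is in place before the bicycle exists.

**Alternative 2:** Ring B is made by inserting C2 between C3 and O1, forming C2–C3 and O1–C2. Cs2CO3 would release the 3-alkylidenepyran-2,4-dione A4 from its sulfinate adduct A3. The ylide of the chiral sulfonium salt A5, in the enantiomer chosen for (2S,3S)-A6, adds to the exocyclic carbon, and the C7a enolate oxygen displaces the sulfide, giving the tetra-O-benzyl ether A6 of the target.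

- Merits: this is the most convergent road. All three rings and both stereocentres are assembled from two halves in one step, and A6 is one deprotection from 26. On step count and convergence it is clearly better than the chosen plan.
- Weak points: the absolute configuration rests on face selection by a chiral sulfide at a transient acceptor. A4 carries an electron-poor pyranone on the reacting carbon, which makes it prone to take up a second pyranone nucleophile or to oligomerise, and leaves an acidic C3–H in the betaine, so the trans preference and the enantioselectivity are open questions for this class.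
- Comparison: the chosen plan sets against the roughly halved step count an aldol of predictable absolute sense and diastereomers that can be separated early, and it avoids an unstable quinone methide.

**Alternative 3:** Only O1–C2 is formed. Controlled-potential anodic oxidation (carbon anode, 2,6-lutidine, hexafluoroisopropanol) of the 3-benzyloxy-4-hydroxyphenyl group of A7 would give a para-quinone methide. The ring A hydroxyl adds to its exocyclic carbon in a 5-exo closure, giving A8, the tri-O-benzyl ether of the target with the catechol 4-hydroxyl free.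

- Merits: no chemical oxidant, no strong acid, one bond formed on a complete skeleton, and trans set by C3. In mildness of the ring-B closure this road is better than the chosen one.
- Weak points: A7 must already hold C3 as a single enantiomer between two pyranone rings, a centre that is hard to set alone and easy to racemise. The quinone methide can tautomerise by loss of that same proton. The 4-benzyloxystyryl-pyranone and the hydroxypyranone enol are oxidisable near the same potential. The differentiated catechol adds protecting-group steps.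
- Comparison: the chosen plan sets against the milder closure the creation of C2 and C3 together, and a key step that needs no selection among several electron-rich π systems.

Key step: step 9

Remark: metal enolates and other ionic forms of a numbered compound are treated as that compound and carry no number of their own.

## Route

Step 1
Reactants: 1 (S)-4-benzyl-1,3-oxazolidin-2-one; 2 methyl 4-chloro-4-oxobutanoate
Product: 3 methyl 4-[(4S)-4-benzyl-2-oxo-1,3-oxazolidin-3-yl]-4-oxobutanoate
Conditions: n-BuLi, THF, −78 °C; then 2, −78 to 0 °C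
Reagents that add atoms: none
Why: N-acylation of the lithiated oxazolidinone by the acid chloride, which reacts far faster than the methyl ester; standard imide formation.

Step 2
Reactants: 3 methyl 4-[(4S)-4-benzyl-2-oxo-1,3-oxazolidin-3-yl]-4-oxobutanoate; 4 3,4-bis(benzyloxy)benzaldehyde
Product: 6 (4S)-4-benzyl-3-{[(2S,3S)-2-[3,4-bis(benzyloxy)phenyl]-5-oxooxolan-3-yl]carbonyl}-1,3-oxazolidin-2-one, via boron syn-aldolate 5 (not isolated)
Conditions: Bu2BOTf, iPr2NEt, CH2Cl2, 0 °C; 4, −78 °C to rt; pH 7 buffer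
Reagents that add atoms: none
Why: Evans syn-aldol: only the imide is enolised, and the Z boron enolate adds through a Zimmerman–Traxler chair on the face opposite the auxiliary benzyl group, setting both centres as (3S,4S) in 5. The aldolate oxygen then acylates itself with the methyl ester (5-exo-trig), and a syn aldol can only give the 2,3-trans lactone.

Step 3
Reactants: 6 (4S)-4-benzyl-3-{[(2S,3S)-2-[3,4-bis(benzyloxy)phenyl]-5-oxooxolan-3-yl]carbonyl}-1,3-oxazolidin-2-one
Product: 8 (2S,3S)-2-[3,4-bis(benzyloxy)phenyl]-5-oxooxolane-3-carboxylic acid, via lithium percarboxylate 7 (not isolated)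
Conditions: LiOH, H2O2, THF–H2O, 0 °C; Na2SO3; HCl to pH 2
Reagents that add atoms: hydrogen peroxide, OO
Why: Hydroperoxide attacks the exocyclic imide carbonyl selectively (auxiliary cleavage) and sulfite reduces the percarboxylate. Any lactone opened by base re-closes on acidification by acyl–oxygen lactonisation, so neither centre is touched.

Step 4
Reactants: 8 (2S,3S)-2-[3,4-bis(benzyloxy)phenyl]-5-oxooxolane-3-carboxylic acid
Product: 9 (4R,5S)-5-[3,4-bis(benzyloxy)phenyl]-4-(hydroxymethyl)oxolan-2-one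
Conditions: BH3·SMe2, THF, 0 °C to rt; MeOH
Reagents that add atoms: none
Why: Borane reduces a carboxylic acid through its acyloxyborane much faster than a lactone (chemoselective acid reduction). The descriptor at C4 changes by priority only; the alcohol is silylated at once to forestall translactonisation.

Step 5
Reactants: 9 (4R,5S)-5-[3,4-bis(benzyloxy)phenyl]-4-(hydroxymethyl)oxolan-2-one
Product: 10 (4R,5S)-5-[3,4-bis(benzyloxy)phenyl]-4-{[(tert-butyldiphenylsilyl)oxy]methyl}oxolan-2-one
Conditions: TBDPSCl, imidazole, DMF, rt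
Reagents that add atoms: tert-butyl(chloro)diphenylsilane, CC(C)(C)[Si](Cl)(c1ccccc1)c1ccccc1
Why: Standard silylation of a primary alcohol; this silyl ether is chosen for its resistance to amide bases and to the acid of step 9.

Step 6
Reactants: 10 (4R,5S)-5-[3,4-bis(benzyloxy)phenyl]-4-{[(tert-butyldiphenylsilyl)oxy]methyl}oxolan-2-one
Product: 11 (4R,5S)-3-acetyl-5-[3,4-bis(benzyloxy)phenyl]-4-{[(tert-butyldiphenylsilyl)oxy]methyl}oxolan-2-one (C3 labile, 3,4-trans keto form in equilibrium with its enol)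
Conditions: LiN(SiMe3)2 (2.2 equiv), THF, −78 °C; AcCl; AcOH
Reagents that add atoms: acetyl chloride, CC(=O)Cl
Why: Claisen-type C-acylation of the lithium lactone enolate, with a second equivalent of base because the β-keto lactone is more acidic than 10. The enolate has no β-leaving group, and the new C3 centre is a labile β-dicarbonyl position of no consequence.

Step 7
Reactants: 12 (E)-3-[4-(benzyloxy)phenyl]prop-2-enoic acid
Product: 14 (E)-3-[4-(benzyloxy)phenyl]-N-methoxy-N-methylprop-2-enamide, via acyl imidazole 13 (not isolated)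
Conditions: CDI, CH2Cl2, rt; MeNH(OMe)·HCl, rt
Reagents that add atoms: N,O-dimethylhydroxylamine hydrochloride, CNOC.Cl
Why: Carbonyldiimidazole activation followed by aminolysis, the standard Weinreb amide synthesis; the E double bond is not involved.

Step 8
Reactants: 11 (4R,5S)-3-acetyl-5-[3,4-bis(benzyloxy)phenyl]-4-{[(tert-butyldiphenylsilyl)oxy]methyl}oxolan-2-one; 14 (E)-3-[4-(benzyloxy)phenyl]-N-methoxy-N-methylprop-2-enamide
Product: 15 (4R,5S)-3-{(E)-5-[4-(benzyloxy)phenyl]-3-oxopent-4-enoyl}-5-[3,4-bis(benzyloxy)phenyl]-4-{[(tert-butyldiphenylsilyl)oxy]methyl}oxolan-2-one (C3 labile, mixture of enol forms)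
Conditions: LiN(iPr)2 (2.3 equiv), THF, −78 to −20 °C; 14, −78 to 0 °C; AcOH
Reagents that add atoms: none
Why: 1,3-Dicarbonyl dianion acylation: the second deprotonation takes place at the acetyl methyl group, and this more reactive terminal carbanion attacks the Weinreb amide at the carbonyl. The chelated tetrahedral adduct prevents over-addition and releases the triketone only on acidic quench.

Step 9
Reactants: 15 (4R,5S)-3-{(E)-5-[4-(benzyloxy)phenyl]-3-oxopent-4-enoyl}-5-[3,4-bis(benzyloxy)phenyl]-4-{[(tert-butyldiphenylsilyl)oxy]methyl}oxolan-2-one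
Product: 17 (2S,3R)-2-[3,4-bis(benzyloxy)phenyl]-6-{(E)-2-[4-(benzyloxy)phenyl]ethenyl}-3-{[(tert-butyldiphenylsilyl)oxy]methyl}-2,3-dihydro-4H-furo[3,2-c]pyran-4-one, via hydroxyalkyl hydroxypyranone 16 (not isolated)
Conditions: TsOH·H2O (0.2 equiv), 4 Å MS, toluene, 80 °C
Reagents that add atoms: none
Why: Acid-catalysed translactonisation–cyclodehydration cascade. Protonation of the lactone carbonyl C4 lets the enol oxygen of the C6 ketone add in a 6-exo-trig acyl substitution, and collapse of the adduct with expulsion of the lactone oxygen forms C4–O5 and ring A and frees the C2 hydroxyl in 16. That hydroxyl then adds to C7a of the pyran-2,4-dione tautomer (5-exo-trig) and water is lost, forming O1–C7a and ring B; the sieves remove the water and drive the sequence. The closest known reaction types are the acid-catalysed acyl-lactone rearrangement of α-acyl-γ-butyrolactones to 4,5-dihydrofuran-3-carboxylic acid derivatives and the cyclisation of 3,5-dioxo esters to 4-hydroxy-2-pyranones, run here in one flask. No stereocentre is formed: C2–O1 and C3 are not touched, so the 4,5-trans lactone becomes the 2,3-trans ring B, and if C2 should ionise, re-closure anti to the C3 substituent returns the same isomer. The selectivity needed is closure of O1 onto C7a (4-alkoxy-2-pyranone) rather than loss of water from the C4 adduct with O1 still on C4 (2-alkoxy-4-pyranone isomer); it is secured because the ionisable C2–O bond lets the two isomers interconvert under the acid and the 4-alkoxy-2-pyranone is the more stable. The silyl ether keeps the primary oxygen on C3 from competing for C7a.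

Step 10
Reactants: 17 (2S,3R)-2-[3,4-bis(benzyloxy)phenyl]-6-{(E)-2-[4-(benzyloxy)phenyl]ethenyl}-3-{[(tert-butyldiphenylsilyl)oxy]methyl}-2,3-dihydro-4H-furo[3,2-c]pyran-4-one
Product: 18 (2S,3R)-2-[3,4-bis(benzyloxy)phenyl]-6-{(E)-2-[4-(benzyloxy)phenyl]ethenyl}-3-(hydroxymethyl)-2,3-dihydro-4H-furo[3,2-c]pyran-4-one
Conditions: HF·pyridine, pyridine, THF, 0 °C to rt
Reagents that add atoms: none
Why: Fluoride-driven cleavage of the Si–O bond; the buffered reagent is neither basic nor nucleophilic enough to harm the pyranone, the benzyl ethers or C2–O1.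

Step 11
Reactants: 18 (2S,3R)-2-[3,4-bis(benzyloxy)phenyl]-6-{(E)-2-[4-(benzyloxy)phenyl]ethenyl}-3-(hydroxymethyl)-2,3-dihydro-4H-furo[3,2-c]pyran-4-one
Product: 19 (2S,3S)-2-[3,4-bis(benzyloxy)phenyl]-6-{(E)-2-[4-(benzyloxy)phenyl]ethenyl}-4-oxo-2,3-dihydro-4H-furo[3,2-c]pyran-3-carbaldehyde
Conditions: Dess–Martin periodinane, NaHCO3, CH2Cl2, 0 °C to rt
Reagents that add atoms: none
Why: Dess–Martin oxidation under buffered, non-basic conditions. The aldehyde is enolisable, but epimerisation at C3 returns to trans under C2 control; it is used crude.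

Step 12
Reactants: 20 2,2,6-trimethyl-4H-1,3-dioxin-4-one
Product: 21 [(2,2-dimethyl-6-methylidene-6H-1,3-dioxin-4-yl)oxy]trimethylsilane
Conditions: LiN(iPr)2, THF, −78 °C; Me3SiCl
Reagents that add atoms: chlorotrimethylsilane, C[Si](C)(C)Cl
Why: γ-Deprotonation of the vinylogous ester and O-silylation of the dienolate, the standard preparation of this silyl dienol ether.

Step 13
Reactants: 19 (2S,3S)-2-[3,4-bis(benzyloxy)phenyl]-6-{(E)-2-[4-(benzyloxy)phenyl]ethenyl}-4-oxo-2,3-dihydro-4H-furo[3,2-c]pyran-3-carbaldehyde; 21 [(2,2-dimethyl-6-methylidene-6H-1,3-dioxin-4-yl)oxy]trimethylsilane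
Product: 22 6-{2-[(2S,3R)-2-[3,4-bis(benzyloxy)phenyl]-6-{(E)-2-[4-(benzyloxy)phenyl]ethenyl}-4-oxo-2,3-dihydro-4H-furo[3,2-c]pyran-3-yl]-2-hydroxyethyl}-2,2-dimethyl-4H-1,3-dioxin-4-one (both carbinol epimers)
Conditions: BF3·OEt2, CH2Cl2, −78 °C; H2O
Reagents that add atoms: none
Why: Vinylogous Mukaiyama aldol: the BF3-activated aldehyde is attacked by the exocyclic γ-carbon of the dienol ether, and no base meets the C3–H. The carbinol centre is formed without control and is removed in step 14.

Step 14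
Reactants: 22 6-{2-[(2S,3R)-2-[3,4-bis(benzyloxy)phenyl]-6-{(E)-2-[4-(benzyloxy)phenyl]ethenyl}-4-oxo-2,3-dihydro-4H-furo[3,2-c]pyran-3-yl]-2-hydroxyethyl}-2,2-dimethyl-4H-1,3-dioxin-4-one
Product: 23 6-{2-[(2S,3S)-2-[3,4-bis(benzyloxy)phenyl]-6-{(E)-2-[4-(benzyloxy)phenyl]ethenyl}-4-oxo-2,3-dihydro-4H-furo[3,2-c]pyran-3-yl]-2-oxoethyl}-2,2-dimethyl-4H-1,3-dioxin-4-one
Conditions: Dess–Martin periodinane, NaHCO3, CH2Cl2, rt
Reagents that add atoms: none
Why: Dess–Martin oxidation of the secondary alcohol to the β-keto dioxinone; both epimers of 22 converge, and enolisation is expected towards the CH2 group and not towards C3.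

Step 15
Reactants: 23 6-{2-[(2S,3S)-2-[3,4-bis(benzyloxy)phenyl]-6-{(E)-2-[4-(benzyloxy)phenyl]ethenyl}-4-oxo-2,3-dihydro-4H-furo[3,2-c]pyran-3-yl]-2-oxoethyl}-2,2-dimethyl-4H-1,3-dioxin-4-one
Product: 25 (2S,3S)-2-[3,4-bis(benzyloxy)phenyl]-6-{(E)-2-[4-(benzyloxy)phenyl]ethenyl}-3-(4-hydroxy-2-oxo-2H-pyran-6-yl)-2,3-dihydro-4H-furo[3,2-c]pyran-4-one, via acylketene 24 (not isolated)
Conditions: toluene (0.01 M), 110 °C
Reagents that add atoms: none
Why: Thermal retro-[4+2] of the dioxinone expels acetone and gives acylketene 24, whose ketone enol adds to the ketene carbon (6π oxa-electrocyclisation) to close the 4-hydroxy-2-pyranone ring C. The medium is neutral, so the trans pair is retained.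

Step 16
Reactants: 25 (2S,3S)-2-[3,4-bis(benzyloxy)phenyl]-6-{(E)-2-[4-(benzyloxy)phenyl]ethenyl}-3-(4-hydroxy-2-oxo-2H-pyran-6-yl)-2,3-dihydro-4H-furo[3,2-c]pyran-4-one
Product: 26 (2S,3S)-2-(3,4-dihydroxyphenyl)-3-(4-hydroxy-2-oxo-2H-pyran-6-yl)-6-[(E)-2-(4-hydroxyphenyl)ethenyl]-2,3-dihydro-4H-furo[3,2-c]pyran-4-one
Conditions: BCl3, C6HMe5, CH2Cl2, −78 °C; MeOH
Reagents that add atoms: none
Why: Lewis-acid cleavage of aryl benzyl ethers with pentamethylbenzene as trap for the benzyl cations. The low temperature and the absence of hydrogen should spare the styryl double bond, both lactones and the C2–O1 bond.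

## Compound list

1 | (S)-4-benzyl-1,3-oxazolidin-2-one | O=C1N[C@@H](Cc2ccccc2)CO1 | starting material
2 | methyl 4-chloro-4-oxobutanoate | COC(=O)CCC(=O)Cl | starting material
3 | methyl 4-[(4S)-4-benzyl-2-oxo-1,3-oxazolidin-3-yl]-4-oxobutanoate | COC(=O)CCC(=O)N1[C@@H](Cc2ccccc2)COC1=O | intermediate
4 | 3,4-bis(benzyloxy)benzaldehyde | O=Cc1ccc(OCc2ccccc2)c(OCc2ccccc2)c1 | starting material
5 | dibutylboron aldolate of methyl (3S,4S)-3-{[(4S)-4-benzyl-2-oxo-1,3-oxazolidin-3-yl]carbonyl}-4-[3,4-bis(benzyloxy)phenyl]-4-hydroxybutanoate | COC(=O)C[C@H](C(=O)N1[C@@H](Cc2ccccc2)COC1=O)[C@H](OB(CCCC)CCCC)c1ccc(OCc2ccccc2)c(OCc2ccccc2)c1 | intermediate (not isolated)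
6 | (4S)-4-benzyl-3-{[(2S,3S)-2-[3,4-bis(benzyloxy)phenyl]-5-oxooxolan-3-yl]carbonyl}-1,3-oxazolidin-2-one | O=C1OC[C@H](Cc2ccccc2)N1C(=O)[C@H]1CC(=O)O[C@@H]1c1ccc(OCc2ccccc2)c(OCc2ccccc2)c1 | intermediate
7 | lithium (2S,3S)-2-[3,4-bis(benzyloxy)phenyl]-5-oxooxolane-3-carboperoxoate | [Li+].[O-]OC(=O)[C@H]1CC(=O)O[C@@H]1c1ccc(OCc2ccccc2)c(OCc2ccccc2)c1 | intermediate (not isolated)
8 | (2S,3S)-2-[3,4-bis(benzyloxy)phenyl]-5-oxooxolane-3-carboxylic acid | OC(=O)[C@H]1CC(=O)O[C@@H]1c1ccc(OCc2ccccc2)c(OCc2ccccc2)c1 | intermediate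
9 | (4R,5S)-5-[3,4-bis(benzyloxy)phenyl]-4-(hydroxymethyl)oxolan-2-one | OC[C@H]1CC(=O)O[C@@H]1c1ccc(OCc2ccccc2)c(OCc2ccccc2)c1 | intermediate
10 | (4R,5S)-5-[3,4-bis(benzyloxy)phenyl]-4-{[(tert-butyldiphenylsilyl)oxy]methyl}oxolan-2-one | CC(C)(C)[Si](c1ccccc1)(c1ccccc1)OC[C@H]1CC(=O)O[C@@H]1c1ccc(OCc2ccccc2)c(OCc2ccccc2)c1 | intermediate
11 | (4R,5S)-3-acetyl-5-[3,4-bis(benzyloxy)phenyl]-4-{[(tert-butyldiphenylsilyl)oxy]methyl}oxolan-2-one (C3 labile) | CC(C)(C)[Si](c1ccccc1)(c1ccccc1)OC[C@H]1C(C(C)=O)C(=O)O[C@@H]1c1ccc(OCc2ccccc2)c(OCc2ccccc2)c1 | intermediate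
12 | (E)-3-[4-(benzyloxy)phenyl]prop-2-enoic acid | O=C(O)/C=C/c1ccc(OCc2ccccc2)cc1 | starting material
13 | (E)-3-[4-(benzyloxy)phenyl]-1-(1H-imidazol-1-yl)prop-2-en-1-one | O=C(/C=C/c1ccc(OCc2ccccc2)cc1)n1ccnc1 | intermediate (not isolated)
14 | (E)-3-[4-(benzyloxy)phenyl]-N-methoxy-N-methylprop-2-enamide | CON(C)C(=O)/C=C/c1ccc(OCc2ccccc2)cc1 | intermediate
15 | (4R,5S)-3-{(E)-5-[4-(benzyloxy)phenyl]-3-oxopent-4-enoyl}-5-[3,4-bis(benzyloxy)phenyl]-4-{[(tert-butyldiphenylsilyl)oxy]methyl}oxolan-2-one (C3 labile) | CC(C)(C)[Si](c1ccccc1)(c1ccccc1)OC[C@H]1C(C(=O)CC(=O)/C=C/c2ccc(OCc3ccccc3)cc2)C(=O)O[C@@H]1c1ccc(OCc2ccccc2)c(OCc2ccccc2)c1 | intermediate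
16 | 6-{(E)-2-[4-(benzyloxy)phenyl]ethenyl}-3-{(1S,2R)-1-[3,4-bis(benzyloxy)phenyl]-3-[(tert-butyldiphenylsilyl)oxy]-1-hydroxypropan-2-yl}-4-hydroxy-2H-pyran-2-one | CC(C)(C)[Si](c1ccccc1)(c1ccccc1)OC[C@@H](c1c(O)cc(/C=C/c2ccc(OCc3ccccc3)cc2)oc1=O)[C@H](O)c1ccc(OCc2ccccc2)c(OCc2ccccc2)c1 | intermediate (not isolated)
17 | (2S,3R)-2-[3,4-bis(benzyloxy)phenyl]-6-{(E)-2-[4-(benzyloxy)phenyl]ethenyl}-3-{[(tert-butyldiphenylsilyl)oxy]methyl}-2,3-dihydro-4H-furo[3,2-c]pyran-4-one | CC(C)(C)[Si](c1ccccc1)(c1ccccc1)OC[C@H]1c2c(cc(/C=C/c3ccc(OCc4ccccc4)cc3)oc2=O)O[C@@H]1c1ccc(OCc2ccccc2)c(OCc2ccccc2)c1 | intermediate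
18 | (2S,3R)-2-[3,4-bis(benzyloxy)phenyl]-6-{(E)-2-[4-(benzyloxy)phenyl]ethenyl}-3-(hydroxymethyl)-2,3-dihydro-4H-furo[3,2-c]pyran-4-one | OC[C@H]1c2c(cc(/C=C/c3ccc(OCc4ccccc4)cc3)oc2=O)O[C@@H]1c1ccc(OCc2ccccc2)c(OCc2ccccc2)c1 | intermediate
19 | (2S,3S)-2-[3,4-bis(benzyloxy)phenyl]-6-{(E)-2-[4-(benzyloxy)phenyl]ethenyl}-4-oxo-2,3-dihydro-4H-furo[3,2-c]pyran-3-carbaldehyde | O=C[C@H]1c2c(cc(/C=C/c3ccc(OCc4ccccc4)cc3)oc2=O)O[C@@H]1c1ccc(OCc2ccccc2)c(OCc2ccccc2)c1 | intermediate
20 | 2,2,6-trimethyl-4H-1,3-dioxin-4-one | CC1=CC(=O)OC(C)(C)O1 | starting material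
21 | [(2,2-dimethyl-6-methylidene-6H-1,3-dioxin-4-yl)oxy]trimethylsilane | C=C1C=C(O[Si](C)(C)C)OC(C)(C)O1 | intermediate
22 | 6-{2-[(2S,3R)-2-[3,4-bis(benzyloxy)phenyl]-6-{(E)-2-[4-(benzyloxy)phenyl]ethenyl}-4-oxo-2,3-dihydro-4H-furo[3,2-c]pyran-3-yl]-2-hydroxyethyl}-2,2-dimethyl-4H-1,3-dioxin-4-one (carbinol epimers) | CC1(C)OC(CC(O)[C@H]2c3c(cc(/C=C/c4ccc(OCc5ccccc5)cc4)oc3=O)O[C@@H]2c2ccc(OCc3ccccc3)c(OCc3ccccc3)c2)=CC(=O)O1 | intermediate
23 | 6-{2-[(2S,3S)-2-[3,4-bis(benzyloxy)phenyl]-6-{(E)-2-[4-(benzyloxy)phenyl]ethenyl}-4-oxo-2,3-dihydro-4H-furo[3,2-c]pyran-3-yl]-2-oxoethyl}-2,2-dimethyl-4H-1,3-dioxin-4-one | CC1(C)OC(CC(=O)[C@H]2c3c(cc(/C=C/c4ccc(OCc5ccccc5)cc4)oc3=O)O[C@@H]2c2ccc(OCc3ccccc3)c(OCc3ccccc3)c2)=CC(=O)O1 | intermediate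
24 | 5-[(2S,3S)-2-[3,4-bis(benzyloxy)phenyl]-6-{(E)-2-[4-(benzyloxy)phenyl]ethenyl}-4-oxo-2,3-dihydro-4H-furo[3,2-c]pyran-3-yl]pent-1-ene-1,3,5-trione | O=C=CC(=O)CC(=O)[C@H]1c2c(cc(/C=C/c3ccc(OCc4ccccc4)cc3)oc2=O)O[C@@H]1c1ccc(OCc2ccccc2)c(OCc2ccccc2)c1 | intermediate (not isolated)
25 | (2S,3S)-2-[3,4-bis(benzyloxy)phenyl]-6-{(E)-2-[4-(benzyloxy)phenyl]ethenyl}-3-(4-hydroxy-2-oxo-2H-pyran-6-yl)-2,3-dihydro-4H-furo[3,2-c]pyran-4-one | O=c1cc(O)cc([C@H]2c3c(cc(/C=C/c4ccc(OCc5ccccc5)cc4)oc3=O)O[C@@H]2c2ccc(OCc3ccccc3)c(OCc3ccccc3)c2)o1 | intermediate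
26 | (2S,3S)-2-(3,4-dihydroxyphenyl)-3-(4-hydroxy-2-oxo-2H-pyran-6-yl)-6-[(E)-2-(4-hydroxyphenyl)ethenyl]-2,3-dihydro-4H-furo[3,2-c]pyran-4-one | O=c1cc(O)cc([C@H]2c3c(cc(/C=C/c4ccc(O)cc4)oc3=O)O[C@@H]2c2ccc(O)c(O)c2)o1 | target

## Step count and risk

Total: 16 steps. Longest linear sequence: 14 steps (steps 1–6, 8–11 and 13–16, from 1 and 2); steps 7 and 12 prepare the side-arm reagents 14 and 21.

**Step 9 (key step).** Three things may go wrong.
- Closure through the wrong oxygen: water is lost from the C4 adduct while O1 stays on C4, giving the linear 4-pyranone skeleton.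
- Ionisation at C2 followed by loss of the C3 proton, which would erase C3 and lower the enantiomeric purity after re-closure.
- Partial loss of the silyl group, which would let the primary oxygen close onto C7a.

Fallback: the two rings are closed one after the other by the two parent reactions. From 11, methanolic HCl at 0 °C should effect the acyl-lactone rearrangement to methyl (4R,5S)-5-[3,4-bis(benzyloxy)phenyl]-4-{[(tert-butyldiphenylsilyl)oxy]methyl}-2-methyl-4,5-dihydrofuran-3-carboxylate F1, which already holds ring B and O1–C7a. Deprotonation of its 2-methyl group with LiN(iPr)2 and acylation with 14 should give the δ-keto ester methyl (4R,5S)-2-{(E)-4-[4-(benzyloxy)phenyl]-2-oxobut-3-en-1-yl}-5-[3,4-bis(benzyloxy)phenyl]-4-{[(tert-butyldiphenylsilyl)oxy]methyl}-4,5-dihydrofuran-3-carboxylate F2. DBU in toluene then closes ring A (C4–O5) with loss of methanol and returns to the route at 17.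

**Step 8.** The dianion may form incompletely, may add in conjugate fashion to the cinnamoyl amide, or may be quenched by proton transfer from the amide. Fallback: from 11 the same dianion is added at −78 °C to (E)-3-[4-(benzyloxy)phenyl]prop-2-enal, an aldol addition in place of the acylation. This gives (4R,5S)-3-{(E)-5-[4-(benzyloxy)phenyl]-3-hydroxypent-4-enoyl}-5-[3,4-bis(benzyloxy)phenyl]-4-{[(tert-butyldiphenylsilyl)oxy]methyl}oxolan-2-one F3, whose allylic alcohol is oxidised with MnO2 to return at 15.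

**Step 13.** The aldehyde carries an acidic C3–H with a β-oxygen. It may enolise and open ring B by retro-oxa-Michael elimination under the Lewis acid or on handling, and α-attack of the dienol ether may compete. Fallback: from 18, TEMPO with PhI(OAc)2 in MeCN–water should give (2S,3S)-2-[3,4-bis(benzyloxy)phenyl]-6-{(E)-2-[4-(benzyloxy)phenyl]ethenyl}-4-oxo-2,3-dihydro-4H-furo[3,2-c]pyran-3-carboxylic acid F4. Oxalyl chloride converts it into the corresponding (2S,3S)-3-carbonyl chloride F5. C-acylation of the lithium dienolate of 20 (LiN(SiMe3)2, THF, −78 °C) by F5 returns at 23, so 19 and 22 are never made.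

**Step 16.** Released benzyl cations may alkylate the nucleophilic C3' of ring C and the catechol ring, and the Lewis acid may open the C2–O1 bond. Fallback: the order of the last two events is reversed. From 23 the same debenzylation, applied before ring C exists, should give 6-{2-[(2S,3S)-2-(3,4-dihydroxyphenyl)-6-[(E)-2-(4-hydroxyphenyl)ethenyl]-4-oxo-2,3-dihydro-4H-furo[3,2-c]pyran-3-yl]-2-oxoethyl}-2,2-dimethyl-4H-1,3-dioxin-4-one F6. Neutral thermolysis in dilute dioxane then closes ring C and returns directly at 26.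

**Step 6.** O-acylation, double acylation or ketene formation from acetyl chloride may lower the conversion. Fallback: from 10 the lithium enolate is added to acetaldehyde (aldol addition) to give (4R,5S)-5-[3,4-bis(benzyloxy)phenyl]-4-{[(tert-butyldiphenylsilyl)oxy]methyl}-3-(1-hydroxyethyl)oxolan-2-one F7, and Dess–Martin oxidation returns at 11.

## Further compounds

F1 | step 9 | methyl (4R,5S)-5-[3,4-bis(benzyloxy)phenyl]-4-{[(tert-butyldiphenylsilyl)oxy]methyl}-2-methyl-4,5-dihydrofuran-3-carboxylate | CC(C)(C)[Si](c1ccccc1)(c1ccccc1)OC[C@H]1C(C(=O)OC)=C(C)O[C@@H]1c1ccc(OCc2ccccc2)c(OCc2ccccc2)c1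
F2 | step 9 | methyl (4R,5S)-2-{(E)-4-[4-(benzyloxy)phenyl]-2-oxobut-3-en-1-yl}-5-[3,4-bis(benzyloxy)phenyl]-4-{[(tert-butyldiphenylsilyl)oxy]methyl}-4,5-dihydrofuran-3-carboxylate | CC(C)(C)[Si](c1ccccc1)(c1ccccc1)OC[C@H]1C(C(=O)OC)=C(CC(=O)/C=C/c2ccc(OCc3ccccc3)cc2)O[C@@H]1c1ccc(OCc2ccccc2)c(OCc2ccccc2)c1
F3 | step 8 | (4R,5S)-3-{(E)-5-[4-(benzyloxy)phenyl]-3-hydroxypent-4-enoyl}-5-[3,4-bis(benzyloxy)phenyl]-4-{[(tert-butyldiphenylsilyl)oxy]methyl}oxolan-2-one | CC(C)(C)[Si](c1ccccc1)(c1ccccc1)OC[C@H]1C(C(=O)CC(O)/C=C/c2ccc(OCc3ccccc3)cc2)C(=O)O[C@@H]1c1ccc(OCc2ccccc2)c(OCc2ccccc2)c1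
F4 | step 13 | (2S,3S)-2-[3,4-bis(benzyloxy)phenyl]-6-{(E)-2-[4-(benzyloxy)phenyl]ethenyl}-4-oxo-2,3-dihydro-4H-furo[3,2-c]pyran-3-carboxylic acid | OC(=O)[C@H]1c2c(cc(/C=C/c3ccc(OCc4ccccc4)cc3)oc2=O)O[C@@H]1c1ccc(OCc2ccccc2)c(OCc2ccccc2)c1
F5 | step 13 | (2S,3S)-2-[3,4-bis(benzyloxy)phenyl]-6-{(E)-2-[4-(benzyloxy)phenyl]ethenyl}-4-oxo-2,3-dihydro-4H-furo[3,2-c]pyran-3-carbonyl chloride | ClC(=O)[C@H]1c2c(cc(/C=C/c3ccc(OCc4ccccc4)cc3)oc2=O)O[C@@H]1c1ccc(OCc2ccccc2)c(OCc2ccccc2)c1
F6 | step 16 | 6-{2-[(2S,3S)-2-(3,4-dihydroxyphenyl)-6-[(E)-2-(4-hydroxyphenyl)ethenyl]-4-oxo-2,3-dihydro-4H-furo[3,2-c]pyran-3-yl]-2-oxoethyl}-2,2-dimethyl-4H-1,3-dioxin-4-one | CC1(C)OC(CC(=O)[C@H]2c3c(cc(/C=C/c4ccc(O)cc4)oc3=O)O[C@@H]2c2ccc(O)c(O)c2)=CC(=O)O1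
F7 | step 6 | (4R,5S)-5-[3,4-bis(benzyloxy)phenyl]-4-{[(tert-butyldiphenylsilyl)oxy]methyl}-3-(1-hydroxyethyl)oxolan-2-one | CC(C)(C)[Si](c1ccccc1)(c1ccccc1)OC[C@H]1C(C(C)O)C(=O)O[C@@H]1c1ccc(OCc2ccccc2)c(OCc2ccccc2)c1
A1 | alternative 1 | (2S)-2-[3,4-bis(benzyloxy)phenyl]-7-methyl-2,3-dihydro-4H,5H-pyrano[4,3-b]pyran-4,5-dione | Cc1cc2c(c(=O)o1)C(=O)C[C@@H](c1ccc(OCc3ccccc3)c(OCc3ccccc3)c1)O2
A2 | alternative 1 | methyl (2S,3S)-2-[3,4-bis(benzyloxy)phenyl]-6-methyl-4-oxo-2,3-dihydro-4H-furo[3,2-c]pyran-3-carboxylate | COC(=O)[C@H]1c2c(cc(C)oc2=O)O[C@@H]1c1ccc(OCc2ccccc2)c(OCc2ccccc2)c1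
A3 | alternative 2 | 6-{(E)-2-[4-(benzyloxy)phenyl]ethenyl}-3-{[4-(benzyloxy)-2-oxo-2H-pyran-6-yl](4-methylbenzenesulfonyl)methyl}-4-hydroxy-2H-pyran-2-one | Cc1ccc(cc1)S(=O)(=O)C(c1cc(OCc2ccccc2)cc(=O)o1)c1c(O)cc(/C=C/c2ccc(OCc3ccccc3)cc2)oc1=O
A4 | alternative 2 | 3-{[4-(benzyloxy)-2-oxo-2H-pyran-6-yl]methylidene}-6-{(E)-2-[4-(benzyloxy)phenyl]ethenyl}-2H-pyran-2,4(3H)-dione | O=C1C=C(/C=C/c2ccc(OCc3ccccc3)cc2)OC(=O)C1=Cc1cc(OCc2ccccc2)cc(=O)o1
A5 | alternative 2 | 1-[3,4-bis(benzyloxy)benzyl]-trans-2,5-dimethylthiolan-1-ium tetrafluoroborate (one enantiomer; thiolane stereocentres left unspecified in the SMILES) | CC1CCC(C)[S+]1Cc1ccc(OCc2ccccc2)c(OCc2ccccc2)c1.F[B-](F)(F)F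
A6 | alternative 2 | (2S,3S)-2-[3,4-bis(benzyloxy)phenyl]-3-[4-(benzyloxy)-2-oxo-2H-pyran-6-yl]-6-{(E)-2-[4-(benzyloxy)phenyl]ethenyl}-2,3-dihydro-4H-furo[3,2-c]pyran-4-one | O=c1cc(OCc2ccccc2)cc([C@H]2c3c(cc(/C=C/c4ccc(OCc5ccccc5)cc4)oc3=O)O[C@@H]2c2ccc(OCc3ccccc3)c(OCc3ccccc3)c2)o1
A7 | alternative 3 | 4-(benzyloxy)-6-{(1R)-2-[3-(benzyloxy)-4-hydroxyphenyl]-1-[6-{(E)-2-[4-(benzyloxy)phenyl]ethenyl}-4-hydroxy-2-oxo-2H-pyran-3-yl]ethyl}-2H-pyran-2-one | O=c1cc(OCc2ccccc2)cc([C@H](Cc2ccc(O)c(OCc3ccccc3)c2)c2c(O)cc(/C=C/c3ccc(OCc4ccccc4)cc3)oc2=O)o1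
A8 | alternative 3 | (2S,3S)-2-[3-(benzyloxy)-4-hydroxyphenyl]-3-[4-(benzyloxy)-2-oxo-2H-pyran-6-yl]-6-{(E)-2-[4-(benzyloxy)phenyl]ethenyl}-2,3-dihydro-4H-furo[3,2-c]pyran-4-one | O=c1cc(OCc2ccccc2)cc([C@H]2c3c(cc(/C=C/c4ccc(OCc5ccccc5)cc4)oc3=O)O[C@@H]2c2ccc(O)c(OCc3ccccc3)c2)o1
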